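## Retrosynthetic overview

1. Target 17 comes from pentamethyl ether 16 by global O-demethylation; the C3 isopropyl group of 16 comes from the C3 acetyl group of chromane 12 (methylenation, then hydrogenation).
2. Key disconnection (step 4): the dihydropyran ring of 12 is opened at O1–C8a (aryl ether by displacement of fluoride) and at C2–C3 (aldol), and the isobutyl group is removed from C4 (conjugate addition). This leaves achiral aryl enone 5, i-BuMgBr 6 and the threefold-symmetric trialdehyde 7.
3. Enabling feature: C3 lies between the benzylic C4 and the carbon that becomes the isopropyl methine. With that carbon as a ketone C=O, C4 is the β-carbon of an enone, and conjugate addition there turns C3 into an enolate. The aldolate oxygen then sits five atoms from C8a of ring A, which carries fluorine para to the C6 formyl carbon (masked as an aldimine).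
4. Enone 5 comes from 4-fluoro-2,6-dimethoxybenzaldehyde 1 by bromination, Heck reaction with but-3-en-2-one 3 and imine formation; all three formyl carbons of the target are bought with 1 and 7.
5. Ring order: both benzene rings are purchased; the only ring formed is the dihydropyran ring, in step 4.

Key step: step 4

Remark on numbering: chromane numbering of 17 is used throughout (O1, C2 with the diformyl aryl ring, C3 isopropyl, C4 isobutyl, C4a, C5–C8, C8a); ring A is the benzo ring of the chromane.

Assumption: 1 and 7 are taken as catalogue building blocks, and the ferrocenyl diphosphine enantiomer named in step 4 is assumed to make C4 (S); if the sense of induction is the opposite, its mirror-image ligand is used.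

## Route

Step 1
Reactants: 1 4-fluoro-2,6-dimethoxybenzaldehyde
Product: 2 3-bromo-4-fluoro-2,6-dimethoxybenzaldehyde
Conditions: N-bromosuccinimide (1.05 equiv), MeCN, 0 → 23 °C
Reagents that add atoms: N-bromosuccinimide, O=C1CCC(=O)N1Br
Why: Electrophilic aromatic bromination, in which the two free ring positions are equivalent, each activated by an ortho and a para methoxy group and meta to the formyl group, so a single regioisomer should form and one equivalent of reagent should stop at mono-bromination.

Step 2
Reactants: 2 3-bromo-4-fluoro-2,6-dimethoxybenzaldehyde; 3 but-3-en-2-one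
Product: 4 4-fluoro-2,6-dimethoxy-3-[(1E)-3-oxobut-1-en-1-yl]benzaldehyde
Conditions: Pd2(dba)3 (1.5 mol%), [HP(t-Bu)3]BF4 (6 mol%), Cy2NMe (1.2 equiv), 3 (1.5 equiv), dioxane, 70 °C
Reagents that add atoms: none
Why: Mizoroki–Heck reaction, in which zerovalent palladium with the bulky electron-rich phosphine inserts into the di-ortho-substituted C–Br bond and syn insertion of the enone followed by syn β-hydride elimination should give the (E)-enone while the formyl group stays untouched.

Step 3
Reactants: 4 4-fluoro-2,6-dimethoxy-3-[(1E)-3-oxobut-1-en-1-yl]benzaldehyde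
Product: 5 (3E)-4-{3-[(E)-(tert-butylimino)methyl]-6-fluoro-2,4-dimethoxyphenyl}but-3-en-2-one
Conditions: t-BuNH2 (5 equiv), MgSO4, CH2Cl2, 23 °C; volatiles removed, used crude
Reagents that add atoms: tert-butylamine, CC(C)(C)N
Why: Imine condensation of the aldehyde with a hindered primary amine, which should mask the formyl group against the Grignard reagent and the enolate of step 4 while keeping C8a activated (para C=N) for the later displacement of fluoride, the bulky amine not adding to the hindered β-aryl enone.

Step 4
Reactants: 5 (3E)-4-{3-[(E)-(tert-butylimino)methyl]-6-fluoro-2,4-dimethoxyphenyl}but-3-en-2-one; 6 isobutylmagnesium bromide; 7 2,4,6-trimethoxybenzene-1,3,5-tricarbaldehyde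
Product: 12 (2R,3R,4S)-3-acetyl-2-(3,5-diformyl-2,4,6-trimethoxyphenyl)-5,7-dimethoxy-4-(2-methylpropyl)chromane-6-carbaldehyde, via magnesium enolate 8 (not isolated), via magnesium aldolate 9 (not isolated), via potassium aldolate 10 (not isolated), via aldimine chromane 11 (not isolated)
Conditions: CuBr·SMe2 (5 mol%), (R)-1-[(S)-2-(diphenylphosphino)ferrocenyl]ethyldicyclohexylphosphine (6 mol%), 6 (1.2 equiv), t-BuOMe, −78 °C; then 7 (1.5 equiv), THF, −78 °C; then KOt-Bu (1.1 equiv), DMPU, −78 → 0 °C; aq. citric acid, 23 °C
Reagents that add atoms: water, O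
Why: The chiral copper–diphosphine complex transfers the isobutyl group of 6 to C4 of the enone (catalytic asymmetric conjugate addition of a Grignard reagent to an acyclic enone; the closest known reaction type is the copper/ferrocenyl-diphosphine conjugate addition with aldol trapping of the magnesium enolate), which should fix C4 as (S) under ligand control and release the (Z)-enolate 8 regiospecifically at C3. Enolate 8 should add to one of the three equivalent formyl groups of 7 through a closed six-membered (Zimmerman–Traxler) transition state, the Z geometry giving the syn aldol, which corresponds to the 2,3-trans relationship in the ring. The aldehyde should approach the enolate face opposite the aryl group on C4 while the C4–H lies in the enolate plane (allylic 1,3-strain), which places the acetyl group on C3 cis to the isobutyl group. After exchange of magnesium for potassium the alkoxide oxygen of 10 attacks C8a and expels fluoride by addition–elimination through a Meisenheimer intermediate stabilised by the para aldimine, closing the dihydropyran ring in a 6-exo mode with respect to the C8a=C8 bond. The step needs enantioface selection at C4 (ligand), mono-addition to 7 (its excess), attack at the C–F carbon and not at the methoxy-bearing C5 (fluoride is the far better leaving group in addition–elimination), and ring closure by the alkoxide and not by the enolate oxygen, which is secured by completing the aldol at −78 °C with excess aldehyde before the base is added. Aqueous acid finally hydrolyses the aldimine to the C6 formyl group without affecting the β-aryloxy ketone.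

Step 5
Reactants: 12 (2R,3R,4S)-3-acetyl-2-(3,5-diformyl-2,4,6-trimethoxyphenyl)-5,7-dimethoxy-4-(2-methylpropyl)chromane-6-carbaldehyde
Product: 15 (2R,3S,4S)-2-(3,5-diformyl-2,4,6-trimethoxyphenyl)-5,7-dimethoxy-4-(2-methylpropyl)-3-(prop-1-en-2-yl)chromane-6-carbaldehyde, via tris-aldimine ketone 13 (not isolated), via hydroxysilane 14 (not isolated)
Conditions: t-BuNH2 (excess), 4 Å MS, CH2Cl2, 23 °C, then evaporation; Me3SiCH2MgCl (1.5 equiv), CeCl3 (1.6 equiv), THF, −78 → −40 °C; 2 M aq. HCl, THF, 23 °C
Reagents that add atoms: (trimethylsilyl)methylmagnesium chloride, C[Si](C)(C)C[Mg]Cl; water, O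
Why: Peterson olefination on temporarily masked aldehydes, in which the three formyl groups are first converted into N-tert-butyl aldimines, the weakly basic silylmethylcerium reagent should then add only to the methyl ketone without enolising C3 or opening the β-aryloxy ketone, and aqueous acid eliminates Me3SiOH from the β-hydroxysilane and hydrolyses the aldimines, so that no stereocentre is formed or touched (the C3 descriptor changes only because the priorities change).

Step 6
Reactants: 15 (2R,3S,4S)-2-(3,5-diformyl-2,4,6-trimethoxyphenyl)-5,7-dimethoxy-4-(2-methylpropyl)-3-(prop-1-en-2-yl)chromane-6-carbaldehyde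
Product: 16 (2R,3R,4S)-2-(3,5-diformyl-2,4,6-trimethoxyphenyl)-5,7-dimethoxy-4-(2-methylpropyl)-3-(propan-2-yl)chromane-6-carbaldehyde
Conditions: H2 (1 atm), RhCl(PPh3)3 (5 mol%), benzene–EtOH, 23 °C
Reagents that add atoms: none
Why: Homogeneous hydrogenation with RhCl(PPh3)3 should reduce the 1,1-disubstituted alkene to the isopropyl group and leave the three aryl aldehydes and the benzylic C2–O bond alone, and it creates no stereocentre.

Step 7
Reactants: 16 (2R,3R,4S)-2-(3,5-diformyl-2,4,6-trimethoxyphenyl)-5,7-dimethoxy-4-(2-methylpropyl)-3-(propan-2-yl)chromane-6-carbaldehyde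
Product: 17 (2R,3R,4S)-2-(3,5-diformyl-2,4,6-trihydroxyphenyl)-5,7-dihydroxy-4-(2-methylpropyl)-3-(propan-2-yl)chromane-6-carbaldehyde (CNP0328914.1)
Conditions: BBr3 (12 equiv), CH2Cl2, −78 → 0 °C; then H2O
Reagents that add atoms: none
Why: Lewis-acid cleavage of aryl methyl ethers, in which all five methoxy groups lie ortho to a formyl group that assists by chelation and bromide removes each methyl group by SN2, and if the benzylic C2–O bond ionises reversibly, reclosure should return the isomer with the equatorial C2 aryl group trans to the C3 isopropyl group.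

## Compound list

1 | 4-fluoro-2,6-dimethoxybenzaldehyde | COc1cc(F)cc(OC)c1C=O | starting material
2 | 3-bromo-4-fluoro-2,6-dimethoxybenzaldehyde | COc1cc(F)c(Br)c(OC)c1C=O | intermediate
3 | but-3-en-2-one | CC(=O)C=C | starting material
4 | 4-fluoro-2,6-dimethoxy-3-[(1E)-3-oxobut-1-en-1-yl]benzaldehyde | CC(=O)/C=C/c1c(F)cc(OC)c(C=O)c1OC | intermediate
5 | (3E)-4-{3-[(E)-(tert-butylimino)methyl]-6-fluoro-2,4-dimethoxyphenyl}but-3-en-2-one | CC(=O)/C=C/c1c(F)cc(OC)c(/C=N/C(C)(C)C)c1OC | intermediate
6 | isobutylmagnesium bromide | CC(C)C[Mg]Br | starting material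
7 | 2,4,6-trimethoxybenzene-1,3,5-tricarbaldehyde | COc1c(C=O)c(OC)c(C=O)c(OC)c1C=O | starting material
8 | bromomagnesium (2Z,4S)-4-{3-[(E)-(tert-butylimino)methyl]-6-fluoro-2,4-dimethoxyphenyl}-6-methylhept-2-en-2-olate (formed in the flask) | CC(C)C[C@H](c1c(F)cc(OC)c(/C=N/C(C)(C)C)c1OC)/C=C(/C)O[Mg]Br | intermediate
9 | bromomagnesium (1R,2R,3S)-2-acetyl-3-{3-[(E)-(tert-butylimino)methyl]-6-fluoro-2,4-dimethoxyphenyl}-1-(3,5-diformyl-2,4,6-trimethoxyphenyl)-5-methylhexan-1-olate, the syn aldolate (formed in the flask) | CC(C)C[C@H](c1c(F)cc(OC)c(/C=N/C(C)(C)C)c1OC)[C@@H](C(C)=O)[C@@H](O[Mg]Br)c1c(OC)c(C=O)c(OC)c(C=O)c1OC | intermediate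
10 | potassium salt of the same (1R,2R,3S) aldolate (formed in the flask) | CC(C)C[C@H](c1c(F)cc(OC)c(/C=N/C(C)(C)C)c1OC)[C@@H](C(C)=O)[C@@H]([O-])c1c(OC)c(C=O)c(OC)c(C=O)c1OC.[K+] | intermediate
11 | 5-{(2R,3R,4S)-3-acetyl-6-[(E)-(tert-butylimino)methyl]-5,7-dimethoxy-4-(2-methylpropyl)chroman-2-yl}-2,4,6-trimethoxybenzene-1,3-dicarbaldehyde (formed in the flask) | CC(C)C[C@@H]1c2c(cc(OC)c(/C=N/C(C)(C)C)c2OC)O[C@@H](c2c(OC)c(C=O)c(OC)c(C=O)c2OC)[C@@H]1C(C)=O | intermediate
12 | (2R,3R,4S)-3-acetyl-2-(3,5-diformyl-2,4,6-trimethoxyphenyl)-5,7-dimethoxy-4-(2-methylpropyl)chromane-6-carbaldehyde | CC(C)C[C@@H]1c2c(cc(OC)c(C=O)c2OC)O[C@@H](c2c(OC)c(C=O)c(OC)c(C=O)c2OC)[C@@H]1C(C)=O | intermediate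
13 | tris(N-tert-butyl aldimine) of 12, (2R,3R,4S) (formed in the flask) | CC(C)C[C@@H]1c2c(cc(OC)c(/C=N/C(C)(C)C)c2OC)O[C@@H](c2c(OC)c(/C=N/C(C)(C)C)c(OC)c(/C=N/C(C)(C)C)c2OC)[C@@H]1C(C)=O | intermediate
14 | tris(N-tert-butyl aldimine) carrying a 2-hydroxy-1-(trimethylsilyl)propan-2-yl group at C3, (2R,3R,4S), carbinol centre unassigned (formed in the flask as its alkoxide) | CC(C)C[C@@H]1c2c(cc(OC)c(/C=N/C(C)(C)C)c2OC)O[C@@H](c2c(OC)c(/C=N/C(C)(C)C)c(OC)c(/C=N/C(C)(C)C)c2OC)[C@@H]1C(C)(O)C[Si](C)(C)C | intermediate
15 | (2R,3S,4S)-2-(3,5-diformyl-2,4,6-trimethoxyphenyl)-5,7-dimethoxy-4-(2-methylpropyl)-3-(prop-1-en-2-yl)chromane-6-carbaldehyde | CC(C)C[C@@H]1c2c(cc(OC)c(C=O)c2OC)O[C@@H](c2c(OC)c(C=O)c(OC)c(C=O)c2OC)[C@@H]1C(C)=C | intermediate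
16 | (2R,3R,4S)-2-(3,5-diformyl-2,4,6-trimethoxyphenyl)-5,7-dimethoxy-4-(2-methylpropyl)-3-(propan-2-yl)chromane-6-carbaldehyde | CC(C)C[C@@H]1c2c(cc(OC)c(C=O)c2OC)O[C@@H](c2c(OC)c(C=O)c(OC)c(C=O)c2OC)[C@@H]1C(C)C | intermediate
17 | (2R,3R,4S)-2-(3,5-diformyl-2,4,6-trihydroxyphenyl)-5,7-dihydroxy-4-(2-methylpropyl)-3-(propan-2-yl)chromane-6-carbaldehyde (CNP0328914.1) | CC(C)C[C@@H]1c2c(cc(O)c(C=O)c2O)O[C@@H](c2c(O)c(C=O)c(O)c(C=O)c2O)[C@@H]1C(C)C | target

## Step count and risks

Total step count: 7. Longest linear sequence: 7 steps (1 to 17).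

Steps most likely to fail:

Step 4. After the exchange to potassium the aldolate can revert to enolate and aldehyde. The enolate oxygen may then displace fluoride itself (six-membered closure to a 4H-chromene), or the fragments may recombine with loss of the kinetic C2/C3 configuration. Enantioface selection in the conjugate addition may also be poor on the di-ortho-substituted aryl enone. The fallback separates the three events with known chemistry. It sets out from 5: the same copper-catalysed conjugate addition of 6 is quenched with Me3SiCl to give the silyl enol ether (E)-N-tert-butyl-1-{4-fluoro-2,6-dimethoxy-3-[(2Z,4S)-6-methyl-2-(trimethylsilyloxy)hept-2-en-4-yl]phenyl}methanimine F1, on which the enantiomeric purity can be measured. A Mukaiyama aldol addition of F1 to 7 (BF3·OEt2, CH2Cl2, −78 °C, aqueous acidic work-up that also hydrolyses the aldimine) should give the β-hydroxy ketone (3R,4S)-3-[(R)-(3,5-diformyl-2,4,6-trimethoxyphenyl)(hydroxy)methyl]-4-(6-fluoro-3-formyl-2,4-dimethoxyphenyl)-6-methylheptan-2-one F2, to be separated from its diastereomers. F2 is then closed with Cs2CO3 in DMF at 23 °C (displacement of fluoride para to the now free formyl group, with no enolate generated beforehand), which comes back to the route at 12.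

Step 5. Masking of the three hindered formyl groups may be incomplete, so that the silylmethyl nucleophile adds to an aldehyde, or the nucleophile may add to an aldimine. If the medium turns basic, C3 can enolise, with epimerisation or E1cB loss of the aryloxide (ring opening at O1–C2). The fallback sets out from 12. The three formyl groups are converted into 1,3-dioxolanes with 1,2-bis(trimethylsilyloxy)ethane and catalytic Me3SiOTf in CH2Cl2 at −78 °C (aldehydes react, the hindered ketone does not) to give (2R,3R,4S)-3-acetyl-6-(1,3-dioxolan-2-yl)-2-[3,5-di(1,3-dioxolan-2-yl)-2,4,6-trimethoxyphenyl]-5,7-dimethoxy-4-(2-methylpropyl)chromane F3. Neutral methylenation with Cp2TiMe2 in toluene at 65 °C should give the 3-(prop-1-en-2-yl) tris-dioxolane F4, and aqueous HCl in THF removes the acetals and comes back to the route at 15.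

Step 7. The strong Lewis acid may ionise the benzylic C2–O1 bond, with ring opening or bromination at C2. Cleavage may also stall after the first demethylation next to each chelated formyl group, or the formyl groups may degrade. The fallback goes from 16 directly to 17 by nucleophilic dealkylation with NaSEt in DMF at 110 °C, followed by acidification. The thiolate attacks the methyl carbons in SN2 fashion, each aryloxide leaving group is stabilised by an ortho formyl group, and no Lewis acid reaches the benzylic ether. No new compound arises (entry F0).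

## Further compounds

F1 | step 4 | (E)-N-tert-butyl-1-{4-fluoro-2,6-dimethoxy-3-[(2Z,4S)-6-methyl-2-(trimethylsilyloxy)hept-2-en-4-yl]phenyl}methanimine | CC(C)C[C@H](c1c(F)cc(OC)c(/C=N/C(C)(C)C)c1OC)/C=C(/C)O[Si](C)(C)C
F2 | step 4 | (3R,4S)-3-[(R)-(3,5-diformyl-2,4,6-trimethoxyphenyl)(hydroxy)methyl]-4-(6-fluoro-3-formyl-2,4-dimethoxyphenyl)-6-methylheptan-2-one | CC(C)C[C@H](c1c(F)cc(OC)c(C=O)c1OC)[C@@H](C(C)=O)[C@@H](O)c1c(OC)c(C=O)c(OC)c(C=O)c1OC
F3 | step 5 | (2R,3R,4S)-3-acetyl-6-(1,3-dioxolan-2-yl)-2-[3,5-di(1,3-dioxolan-2-yl)-2,4,6-trimethoxyphenyl]-5,7-dimethoxy-4-(2-methylpropyl)chromane | CC(C)C[C@@H]1c2c(cc(OC)c(C3OCCO3)c2OC)O[C@@H](c2c(OC)c(C3OCCO3)c(OC)c(C3OCCO3)c2OC)[C@@H]1C(C)=O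
F4 | step 5 | (2R,3S,4S)-6-(1,3-dioxolan-2-yl)-2-[3,5-di(1,3-dioxolan-2-yl)-2,4,6-trimethoxyphenyl]-5,7-dimethoxy-4-(2-methylpropyl)-3-(prop-1-en-2-yl)chromane | CC(C)C[C@@H]1c2c(cc(OC)c(C3OCCO3)c2OC)O[C@@H](c2c(OC)c(C3OCCO3)c(OC)c(C3OCCO3)c2OC)[C@@H]1C(C)=C
F0 | step 7 | none | none
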